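**Strategy.** Atom numbering: ring carbons C1 (acetoxy carbon) to C14 around the 14-membered ring A, epoxide at C12–C13, carbinol carbon C15 on C6. The route rests on disconnecting the C3–C4 bond, which joins the methyl-bearing sp2 carbon of the E-C2=C3 olefin to the ethylene bridge (C4–C5) leading to stereocentre C6. An intramolecular B-alkyl Suzuki–Miyaura coupling closes ring A and fixes the E-trisubstituted olefin in one operation. Its precursor is an open chain with an (E)-alkenyl iodide at C3 and a vinyl group (C5=C4) on C6, already carrying the cis-epoxide, the Z-C8=C9 olefin from nerol and the tertiary alcohol; C1 is inverted last by Mitsunobu acetylation.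

Key step: step 16

Remark: the C1 and C13 oxygens of the target are 1,3-anti, whereas hydroxyl-directed epoxidation of a (Z)-homoallylic alcohol is expected to be 1,3-syn, so C1 is carried as the S epimer and inverted in the last step.

Step 1
Reactants: 1 nerol
Product: 2 1-({[(2Z)-3,7-dimethylocta-2,6-dien-1-yl]oxy}methyl)-4-methoxybenzene (neryl PMB ether)
Conditions: NaH, PMBCl, Bu4NI (cat.), THF/DMF, 0 °C to rt
Reagents that add atoms: 4-methoxybenzyl chloride, COc1ccc(CCl)cc1
Why: Williamson etherification of the primary allylic alkoxide gives an ether that survives every step up to its oxidative removal in step 11 and inductively deactivates the C8=C9 olefin.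

Step 2
Reactants: 2 neryl PMB ether
Product: 3 rac-3-{(3Z)-5-[(4-methoxybenzyl)oxy]-3-methylpent-3-en-1-yl}-2,2-dimethyloxirane
Conditions: mCPBA (1.0 equiv), NaHCO3, CH2Cl2, −20 °C
Reagents that add atoms: 3-chloroperoxybenzoic acid, O=C(OO)c1cccc(Cl)c1
Why: Prilezhaev epoxidation should be site-selective for the terminal trisubstituted olefin because the other one is deactivated by the allylic ether oxygen; the new stereocentre is destroyed in step 3, so no control is needed.

Step 3
Reactants: 3 terminal epoxide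
Product: 4 (4Z)-6-[(4-methoxybenzyl)oxy]-4-methylhex-4-enal
Conditions: H5IO6, THF/H2O, 0 °C
Reagents that add atoms: none
Why: Acid-mediated hydration of the epoxide (water entering at the tertiary carbon) and Malaprade glycol cleavage in one pot release acetone and the C12 aldehyde without touching the Z-olefin or the PMB ether.

Step 4
Reactants: 4 aldehyde
Product: 5 1-({[(2Z,6Z)-7-iodo-3-methylocta-2,6-dien-1-yl]oxy}methyl)-4-methoxybenzene
Conditions: EtPPh3I, n-BuLi, THF, rt; I2, −78 °C; NaHMDS, −20 °C; then 4, −78 °C to rt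
Reagents that add atoms: ethyltriphenylphosphonium iodide, CC[P+](c1ccccc1)(c1ccccc1)c1ccccc1.[I-]; iodine, [I][I]
Why: Stork–Zhao-type Wittig olefination with the non-stabilised ylide Ph3P=C(I)CH3 under kinetic control should give the (Z)-2-iodoalkene (chain cis to iodine), which fixes the C12=C13 geometry needed for the cis-epoxide.

Step 5
Reactants: 5 (Z)-alkenyl iodide
Product: 6 (3Z,7Z)-N-methoxy-9-[(4-methoxybenzyl)oxy]-N,3,7-trimethylnona-3,7-dienamide
Conditions: BrZnCH2C(O)N(OMe)Me (from the bromoamide and Zn dust, THF), Pd(dba)2 (5 mol%), P(t-Bu)3 (5 mol%), THF, rt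
Reagents that add atoms: 2-bromo-N-methoxy-N-methylacetamide, CON(C)C(=O)CBr
Why: Negishi-type cross-coupling of the Reformatsky (zinc amide enolate) reagent with the alkenyl iodide proceeds with retention of olefin geometry under near-neutral conditions that should not move the β,γ-double bond into conjugation.

Step 6
Reactants: 6 Weinreb amide
Product: 7 (6Z,10Z)-12-[(4-methoxybenzyl)oxy]-6,10-dimethyldodeca-6,10-dien-2-yn-4-one
Conditions: 1-propynylmagnesium bromide, THF, −20 to 0 °C; aq. NH4Cl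
Reagents that add atoms: 1-propynylmagnesium bromide, CC#C[Mg]Br
Why: Weinreb ketone synthesis, in which the chelated tetrahedral adduct prevents over-addition and conjugate addition, so the ynone is released only on work-up.

Step 7
Reactants: 7 ynone
Product: 8 (4S,6Z,10Z)-12-[(4-methoxybenzyl)oxy]-6,10-dimethyldodeca-6,10-dien-2-yn-4-ol
Conditions: Ru[(S,S)-TsNCH(Ph)CH(Ph)NH](p-cymene) (1 mol%), i-PrOH, rt
Reagents that add atoms: none
Why: Noyori asymmetric transfer hydrogenation of an acetylenic ketone under base-free conditions, in which the alkynyl group takes the place of the aryl group in the CH/π-controlled transition state, so the (S,S)-ligand should give the (S)-propargylic alcohol (C1).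

Step 8
Reactants: 8 (S)-propargylic alcohol
Product: 9 (2S)-1-[(2R,3S)-3-{(3Z)-5-[(4-methoxybenzyl)oxy]-3-methylpent-3-en-1-yl}-2-methyloxiran-2-yl]pent-3-yn-2-ol
Conditions: VO(acac)2 (5 mol%), t-BuOOH (1.5 equiv, decane), CH2Cl2, 0 °C to rt
Reagents that add atoms: tert-butyl hydroperoxide, CC(C)(C)OO
Why: Hydroxyl-directed vanadium-catalysed epoxidation reaches only the homoallylic C12=C13 olefin, and a chair-like vanadate transition state with the propynyl group equatorial and the C14–H bond eclipsing the olefin (minimal A1,3 strain with the cis C11 substituent) should deliver oxygen syn to the C1 hydroxyl, setting C12 (S) and C13 (R).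

Step 9
Reactants: 9 epoxy alcohol
Product: 10 tert-butyl({(2S)-1-[(2R,3S)-3-{(3Z)-5-[(4-methoxybenzyl)oxy]-3-methylpent-3-en-1-yl}-2-methyloxiran-2-yl]pent-3-yn-2-yl}oxy)dimethylsilane
Conditions: TBSCl, imidazole, DMF, rt
Reagents that add atoms: tert-butyldimethylsilyl chloride, CC(C)(C)[Si](C)(C)Cl
Why: Standard silylation masks the C1 alcohol for the organometallic steps, and the bulky silyl ether also steers the hydrozirconation of step 10.

Step 10
Reactants: 10 silyl ether
Product: 12 tert-butyl{[(2S,3E)-4-iodo-1-[(2R,3S)-3-{(3Z)-5-[(4-methoxybenzyl)oxy]-3-methylpent-3-en-1-yl}-2-methyloxiran-2-yl]pent-3-en-2-yl]oxy}dimethylsilane, via alkenylzirconocene chloride 11 (not isolated)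
Conditions: Cp2Zr(H)Cl (2.5 equiv), THF, rt; then I2, 0 °C
Reagents that add atoms: iodine, [I][I]
Why: Syn-hydrozirconation with excess Schwartz reagent equilibrates zirconium to the less hindered methyl-bearing carbon C3, distal to the silyloxy group, and iodinolysis with retention gives the (E)-alkenyl iodide, while the hindered epoxide and the trisubstituted olefin should be left alone at room temperature.

Step 11
Reactants: 12 PMB ether
Product: 13 (2Z)-5-[(2S,3R)-3-{(2S,3E)-2-[(tert-butyldimethylsilyl)oxy]-4-iodopent-3-en-1-yl}-3-methyloxiran-2-yl]-3-methylpent-2-en-1-ol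
Conditions: DDQ, CH2Cl2/pH 7 buffer, 0 °C
Reagents that add atoms: none
Why: Oxidative cleavage of the 4-methoxybenzyl ether through its oxocarbenium ion frees the primary allylic alcohol without acid, so the silyl ether, epoxide and alkenyl iodide remain.

Step 12
Reactants: 13 allylic alcohol
Product: 14 {[(2S,3E)-1-[(2R,3S)-3-[(3Z)-5-bromo-3-methylpent-3-en-1-yl]-2-methyloxiran-2-yl]-4-iodopent-3-en-2-yl]oxy}(tert-butyl)dimethylsilane
Conditions: CBr4, PPh3, 2,6-lutidine, CH2Cl2, −20 °C
Reagents that add atoms: tetrabromomethane, BrC(Br)(Br)Br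
Why: Appel bromination of the primary allylic alcohol under cold, buffered conditions is an SN2 displacement that should cause neither allylic transposition nor Z/E isomerisation.

Step 13
Reactants: 15 (4S)-4-benzyl-1,3-oxazolidin-2-one; 16 (2E)-but-2-enoic anhydride
Product: 17 (4S)-4-benzyl-3-[(2E)-but-2-enoyl]-1,3-oxazolidin-2-one
Conditions: Et3N, LiCl, THF, rt
Reagents that add atoms: none
Why: Lithium chloride-mediated N-acylation of the oxazolidinone by the anhydride installs the crotonoyl group without strong base, so the E-enoyl unit is not deconjugated.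

Step 14
Reactants: 14 allylic bromide; 17 N-crotonoyl oxazolidinone
Product: 19 (4S)-4-benzyl-3-[(2S,4Z)-7-[(2S,3R)-3-{(2S,3E)-2-[(tert-butyldimethylsilyl)oxy]-4-iodopent-3-en-1-yl}-3-methyloxiran-2-yl]-2-ethenyl-5-methylhept-4-enoyl]-1,3-oxazolidin-2-one, via sodium dienolate 18 (not isolated)
Conditions: 17 (2 equiv), NaHMDS, THF, −78 °C; then 14, −78 to −40 °C
Reagents that add atoms: none
Why: Evans asymmetric alkylation in its deconjugative form, in which γ-deprotonation gives the chelated (Z)-dienolate and the allylic bromide attacks the α-carbon on the face opposite the benzyl group, setting C6 (S at this stage, the arrangement needed in the target) and unveiling the vinyl group.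

Step 15
Reactants: 19 alkylated imide
Product: 21 (3S,5Z)-8-[(2S,3R)-3-{(2S,3E)-2-[(tert-butyldimethylsilyl)oxy]-4-iodopent-3-en-1-yl}-3-methyloxiran-2-yl]-3-ethenyl-2,6-dimethyloct-5-en-2-ol, via methyl ketone 20 (not isolated)
Conditions: MeMgCl (4 equiv), THF, −40 to 0 °C; aq. NH4Cl
Reagents that add atoms: methylmagnesium chloride, C[Mg]Cl
Why: Double Grignard addition to the more electrophilic exocyclic imide carbonyl expels the oxazolidinone and turns the acyl group into the tertiary carbinol C15, addition to the transient methyl ketone being faster than its enolisation so that C6 should not epimerise.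

Step 16
Reactants: 21 seco alkenyl iodide
Product: 23 2-[(1R,3S,4E,8R,10Z,14S)-3-[(tert-butyldimethylsilyl)oxy]-1,5,11-trimethyl-15-oxabicyclo[12.1.0]pentadeca-4,10-dien-8-yl]propan-2-ol, via B-alkyl-9-BBN borane 22 (not isolated)
Conditions: 9-BBN-H dimer (3 equiv), THF, 0 °C to rt; then slow addition to Pd(dppf)Cl2 (20 mol%), AsPh3 (40 mol%), Cs2CO3, DMF/THF/H2O, 45 °C, final concentration 2 mM
Reagents that add atoms: none
Why: 9-BBN adds anti-Markovnikov to the only monosubstituted olefin (C5=C4) to give the primary borane 22; zerovalent palladium then inserts into the C3–I bond, base-activated transmetalation transfers C4 from the borate to palladium, and reductive elimination forges C3–C4. The closest known reaction type is the intramolecular B-alkyl Suzuki–Miyaura macrocyclisation. Ring A (14-membered carbocycle) closes by sp2–sp3 reductive elimination from a 15-membered palladacycle under high dilution. No new stereocentre is formed; the E geometry of C2=C3 is set by the alkenyl iodide and carried over with retention, and C1, C6, C12 and C13 are spectators. The step needs chemoselective hydroboration (secured by the steric demand of 9-BBN towards the trisubstituted olefin, the alkenyl iodide and the epoxide), ring closure over oligomerisation (slow addition, with the Z-olefin and cis-epoxide as turn elements) and suppression of β-hydride elimination (dppf, AsPh3), while the allylic oxygen at C1 is a silyl ether that zerovalent palladium does not ionise.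

Step 17
Reactants: 23 macrocyclic silyl ether
Product: 24 (1R,3S,4E,8R,10Z,14S)-8-(2-hydroxypropan-2-yl)-1,5,11-trimethyl-15-oxabicyclo[12.1.0]pentadeca-4,10-dien-3-ol
Conditions: TBAF, THF, 0 °C to rt
Reagents that add atoms: none
Why: Fluoride-mediated desilylation frees the (S)-configured allylic alcohol at C1 under conditions that leave the epoxide and the tertiary alcohol untouched.

Step 18
Reactants: 24 (S)-allylic alcohol
Product: 25 (1R,3R,4E,8R,10Z,14S)-8-(2-hydroxypropan-2-yl)-1,5,11-trimethyl-15-oxabicyclo[12.1.0]pentadeca-4,10-dien-3-yl acetate (target)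
Conditions: PPh3, DIAD, AcOH, THF, 0 °C to rt
Reagents that add atoms: acetic acid, CC(O)=O
Why: Mitsunobu esterification activates the secondary allylic alcohol as its alkoxyphosphonium ion and acetate displaces it by SN2 with inversion, turning C1 (S) into C1 (R) while the unreactive tertiary alcohol stays free and SN2′ attack at the fully substituted C3 is disfavoured.

**Compound list**

1 | nerol, (2Z)-3,7-dimethylocta-2,6-dien-1-ol | OC/C=C(/C)CCC=C(C)C | starting material
2 | 1-({[(2Z)-3,7-dimethylocta-2,6-dien-1-yl]oxy}methyl)-4-methoxybenzene | COc1ccc(COC/C=C(/C)CCC=C(C)C)cc1 | intermediate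
3 | rac-3-{(3Z)-5-[(4-methoxybenzyl)oxy]-3-methylpent-3-en-1-yl}-2,2-dimethyloxirane | COc1ccc(COC/C=C(/C)CCC2OC2(C)C)cc1 | intermediate
4 | (4Z)-6-[(4-methoxybenzyl)oxy]-4-methylhex-4-enal | COc1ccc(COC/C=C(/C)CCC=O)cc1 | intermediate
5 | 1-({[(2Z,6Z)-7-iodo-3-methylocta-2,6-dien-1-yl]oxy}methyl)-4-methoxybenzene | COc1ccc(COC/C=C(/C)CC/C=C(/C)I)cc1 | intermediate
6 | (3Z,7Z)-N-methoxy-9-[(4-methoxybenzyl)oxy]-N,3,7-trimethylnona-3,7-dienamide | COc1ccc(COC/C=C(/C)CC/C=C(/C)CC(=O)N(C)OC)cc1 | intermediate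
7 | (6Z,10Z)-12-[(4-methoxybenzyl)oxy]-6,10-dimethyldodeca-6,10-dien-2-yn-4-one | COc1ccc(COC/C=C(/C)CC/C=C(/C)CC(=O)C#CC)cc1 | intermediate
8 | (4S,6Z,10Z)-12-[(4-methoxybenzyl)oxy]-6,10-dimethyldodeca-6,10-dien-2-yn-4-ol | COc1ccc(COC/C=C(/C)CC/C=C(/C)C[C@H](O)C#CC)cc1 | intermediate
9 | (2S)-1-[(2R,3S)-3-{(3Z)-5-[(4-methoxybenzyl)oxy]-3-methylpent-3-en-1-yl}-2-methyloxiran-2-yl]pent-3-yn-2-ol | COc1ccc(COC/C=C(/C)CC[C@@H]2O[C@]2(C)C[C@H](O)C#CC)cc1 | intermediate
10 | tert-butyl({(2S)-1-[(2R,3S)-3-{(3Z)-5-[(4-methoxybenzyl)oxy]-3-methylpent-3-en-1-yl}-2-methyloxiran-2-yl]pent-3-yn-2-yl}oxy)dimethylsilane | COc1ccc(COC/C=C(/C)CC[C@@H]2O[C@]2(C)C[C@H](O[Si](C)(C)C(C)(C)C)C#CC)cc1 | intermediate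
11 | alkenylzirconocene chloride: compound 12 with Cp2Zr(Cl) in place of iodine at C3 (H and Zr cis) | COc1ccc(COC/C=C(/C)CC[C@@H]2O[C@]2(C)C[C@H](O[Si](C)(C)C(C)(C)C)/C=C(\C)[Zr](Cl)(C3C=CC=C3)C3C=CC=C3)cc1 | intermediate
12 | tert-butyl{[(2S,3E)-4-iodo-1-[(2R,3S)-3-{(3Z)-5-[(4-methoxybenzyl)oxy]-3-methylpent-3-en-1-yl}-2-methyloxiran-2-yl]pent-3-en-2-yl]oxy}dimethylsilane | COc1ccc(COC/C=C(/C)CC[C@@H]2O[C@]2(C)C[C@H](O[Si](C)(C)C(C)(C)C)/C=C(\C)I)cc1 | intermediate
13 | (2Z)-5-[(2S,3R)-3-{(2S,3E)-2-[(tert-butyldimethylsilyl)oxy]-4-iodopent-3-en-1-yl}-3-methyloxiran-2-yl]-3-methylpent-2-en-1-ol | OC/C=C(/C)CC[C@@H]1O[C@]1(C)C[C@H](O[Si](C)(C)C(C)(C)C)/C=C(\C)I | intermediate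
14 | {[(2S,3E)-1-[(2R,3S)-3-[(3Z)-5-bromo-3-methylpent-3-en-1-yl]-2-methyloxiran-2-yl]-4-iodopent-3-en-2-yl]oxy}(tert-butyl)dimethylsilane | BrC/C=C(/C)CC[C@@H]1O[C@]1(C)C[C@H](O[Si](C)(C)C(C)(C)C)/C=C(\C)I | intermediate
15 | (4S)-4-benzyl-1,3-oxazolidin-2-one | O=C1N[C@@H](Cc2ccccc2)CO1 | starting material
16 | (2E)-but-2-enoic anhydride (crotonic anhydride) | C/C=C/C(=O)OC(=O)/C=C/C | starting material
17 | (4S)-4-benzyl-3-[(2E)-but-2-enoyl]-1,3-oxazolidin-2-one | C/C=C/C(=O)N1[C@@H](Cc2ccccc2)COC1=O | intermediate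
18 | sodium (1Z)-1-[(4S)-4-benzyl-2-oxo-1,3-oxazolidin-3-yl]buta-1,3-dien-1-olate | C=C/C=C(\[O-])N1[C@@H](Cc2ccccc2)COC1=O.[Na+] | intermediate
19 | (4S)-4-benzyl-3-[(2S,4Z)-7-[(2S,3R)-3-{(2S,3E)-2-[(tert-butyldimethylsilyl)oxy]-4-iodopent-3-en-1-yl}-3-methyloxiran-2-yl]-2-ethenyl-5-methylhept-4-enoyl]-1,3-oxazolidin-2-one | C=C[C@@H](C(=O)N1[C@@H](Cc2ccccc2)COC1=O)C/C=C(/C)CC[C@@H]3O[C@]3(C)C[C@H](O[Si](C)(C)C(C)(C)C)/C=C(\C)I | intermediate
20 | (3S,5Z)-8-[(2S,3R)-3-{(2S,3E)-2-[(tert-butyldimethylsilyl)oxy]-4-iodopent-3-en-1-yl}-3-methyloxiran-2-yl]-3-ethenyl-6-methyloct-5-en-2-one | C=C[C@@H](C(C)=O)C/C=C(/C)CC[C@@H]1O[C@]1(C)C[C@H](O[Si](C)(C)C(C)(C)C)/C=C(\C)I | intermediate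
21 | (3S,5Z)-8-[(2S,3R)-3-{(2S,3E)-2-[(tert-butyldimethylsilyl)oxy]-4-iodopent-3-en-1-yl}-3-methyloxiran-2-yl]-3-ethenyl-2,6-dimethyloct-5-en-2-ol | C=C[C@@H](C(C)(C)O)C/C=C(/C)CC[C@@H]1O[C@]1(C)C[C@H](O[Si](C)(C)C(C)(C)C)/C=C(\C)I | intermediate
22 | (3R,5Z)-3-[2-(9-borabicyclo[3.3.1]nonan-9-yl)ethyl]-8-[(2S,3R)-3-{(2S,3E)-2-[(tert-butyldimethylsilyl)oxy]-4-iodopent-3-en-1-yl}-3-methyloxiran-2-yl]-2,6-dimethyloct-5-en-2-ol | B1(CC[C@@H](C(C)(C)O)C/C=C(/C)CC[C@@H]3O[C@]3(C)C[C@H](O[Si](C)(C)C(C)(C)C)/C=C(\C)I)C2CCCC1CCC2 | intermediate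
23 | 2-[(1R,3S,4E,8R,10Z,14S)-3-[(tert-butyldimethylsilyl)oxy]-1,5,11-trimethyl-15-oxabicyclo[12.1.0]pentadeca-4,10-dien-8-yl]propan-2-ol | CC(C)(C)[Si](C)(C)O[C@@H]1/C=C(\C)CC[C@@H](C(C)(C)O)C/C=C(/C)CC[C@@H]2O[C@]2(C)C1 | intermediate
24 | (1R,3S,4E,8R,10Z,14S)-8-(2-hydroxypropan-2-yl)-1,5,11-trimethyl-15-oxabicyclo[12.1.0]pentadeca-4,10-dien-3-ol | O[C@@H]1/C=C(\C)CC[C@@H](C(C)(C)O)C/C=C(/C)CC[C@@H]2O[C@]2(C)C1 | intermediate
25 | (1R,3R,4E,8R,10Z,14S)-8-(2-hydroxypropan-2-yl)-1,5,11-trimethyl-15-oxabicyclo[12.1.0]pentadeca-4,10-dien-3-yl acetate | CC(=O)O[C@H]1/C=C(\C)CC[C@@H](C(C)(C)O)C/C=C(/C)CC[C@@H]2O[C@]2(C)C1 | target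

**Step count.** Total steps: 18. Longest linear sequence: 17 (steps 1–12 and 14–18; step 13 is the side branch).

**Steps most likely to fail**

Step 16 (ring closure). Oligomerisation may outrun ring closure at the concentration needed for transmetalation, and protodeboronation or β-hydride elimination of the alkylpalladium may precede reductive elimination. The fallback sets out from 21 and comes back at 23. Hydroboration of 21 with 9-BBN and oxidative work-up (NaBO3·4H2O) gives the primary alcohol F1. Appel iodination (I2, PPh3, imidazole, 0 °C) gives the primary iodide F2, the tertiary alcohol being inert. A nickel-catalysed reductive cross-electrophile macrocyclisation (NiBr2(dme), 4,4′-di-tert-butyl-2,2′-bipyridine, Mn powder, NaI, DMA, syringe-pump addition) then joins C3 and C4 without a preformed organometallic and gives 23.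

Step 8 (directed epoxidation). Facial selectivity of the oxygen transfer may be poor, or the propargylic alcohol may be over-oxidised. The fallback sets out from 8 and comes back at 9. Boc2O/DMAP converts 8 into the tert-butyl carbonate F3. Iodine in MeCN at −20 °C triggers iodocarbonate cyclisation through a six-membered chair to the 4,6-cis cyclic iodocarbonate F4, with the C13–O bond syn to the C1–O bond and iodine anti at C12; the remote olefin forms an iodonium ion only reversibly. K2CO3 in MeOH cleaves the carbonate, and the C13 alkoxide displaces iodide at C12 with inversion to give the same syn epoxy alcohol 9.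

Step 18 (Mitsunobu inversion). Configuration may be lost through ionisation of the alkoxyphosphonium ion to an allyl cation, through SN2′ attack or elimination, and the hindered alcohol may react slowly with the weak acid. The fallback sets out from 24 and comes back at 25. Dess–Martin oxidation gives the macrocyclic enone F5. Reagent-controlled CBS reduction ((S)-2-methyl-CBS-oxazaborolidine, catecholborane, −78 °C, the alkenyl group acting as the large substituent) should give the C1-(R) allylic alcohol F6. Ac2O, pyridine and DMAP then acetylate only the secondary alcohol and give 25 with retention.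

**Further compounds**

F1 | step 16 | (3S,5Z)-8-[(2S,3R)-3-{(2S,3E)-2-[(tert-butyldimethylsilyl)oxy]-4-iodopent-3-en-1-yl}-3-methyloxiran-2-yl]-3-(2-hydroxyethyl)-2,6-dimethyloct-5-en-2-ol | OCC[C@@H](C(C)(C)O)C/C=C(/C)CC[C@@H]1O[C@]1(C)C[C@H](O[Si](C)(C)C(C)(C)C)/C=C(\C)I
F2 | step 16 | (3S,5Z)-8-[(2S,3R)-3-{(2S,3E)-2-[(tert-butyldimethylsilyl)oxy]-4-iodopent-3-en-1-yl}-3-methyloxiran-2-yl]-3-(2-iodoethyl)-2,6-dimethyloct-5-en-2-ol | ICC[C@@H](C(C)(C)O)C/C=C(/C)CC[C@@H]1O[C@]1(C)C[C@H](O[Si](C)(C)C(C)(C)C)/C=C(\C)I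
F3 | step 8 | tert-butyl (4S,6Z,10Z)-12-[(4-methoxybenzyl)oxy]-6,10-dimethyldodeca-6,10-dien-2-yn-4-yl carbonate | COc1ccc(COC/C=C(/C)CC/C=C(/C)C[C@H](OC(=O)OC(C)(C)C)C#CC)cc1
F4 | step 8 | (4R,6S)-4-[(1R,4Z)-1-iodo-6-[(4-methoxybenzyl)oxy]-4-methylhex-4-en-1-yl]-4-methyl-6-(prop-1-yn-1-yl)-1,3-dioxan-2-one | COc1ccc(COC/C=C(/C)CC[C@@H](I)[C@@]2(C)C[C@@H](C#CC)OC(=O)O2)cc1
F5 | step 18 | (1R,4E,8R,10Z,14S)-8-(2-hydroxypropan-2-yl)-1,5,11-trimethyl-15-oxabicyclo[12.1.0]pentadeca-4,10-dien-3-one | O=C1/C=C(\C)CC[C@@H](C(C)(C)O)C/C=C(/C)CC[C@@H]2O[C@]2(C)C1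
F6 | step 18 | (1R,3R,4E,8R,10Z,14S)-8-(2-hydroxypropan-2-yl)-1,5,11-trimethyl-15-oxabicyclo[12.1.0]pentadeca-4,10-dien-3-ol | O[C@H]1/C=C(\C)CC[C@@H](C(C)(C)O)C/C=C(/C)CC[C@@H]2O[C@]2(C)C1
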